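**Retrosynthetic overview**
1. Target 7 is cut at all three aryl–Cβ bonds at once: a spermidine tris[(E)-β-borylacrylamide] 5 (three β-acylvinyl anion, i.e. sp2-homoenolate, donors) plus 3 × 4-iodophenol 6 (aryl acceptor).
2. 5 comes from the tris-propiolamide 3 and 3 × bis(pinacolato)diboron 4 by syn boryl-cupration/protonation, which makes Cβ nucleophilic and sets each alkene as E.
3. 3 comes from spermidine 1 and 3 × propiolic acid 2 by threefold N-acylation.
4. No ring is formed; the three benzene rings arrive intact in 6. The only stereo-elements are the three E alkenes, set in step 2 and retained in step 3.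

Assumption: the target has no stereocentre, so "single enantiomer" is read as the single (E,E,E) geometric isomer shown. Each step consumes three molecules of the small partner per spermidine core; one is counted on the Reactants line and the other two are written out on the "Reagents that add atoms" line.

**Step 1**
Reactants: 1 spermidine (N1-(3-aminopropyl)butane-1,4-diamine); 2 propiolic acid (prop-2-ynoic acid)
Product: 3 N1,N5,N10-tri(prop-2-ynoyl)spermidine (each of the three nitrogens carries HC≡C–C(=O)–)
Conditions: 2 (3.6 equiv), DCC (3.6 equiv), CH2Cl2, −10 °C, 15 min; then 1 (1.0 equiv) dropwise, −10 → 0 °C, 3 h; filter, chromatography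
Reagents that add atoms: propiolic acid, two further molecules (C#CC(=O)O.C#CC(=O)O)
Why: Carbodiimide (Steglich-type) amide coupling in which three molecules of pre-activated propiolic acid acylate the two primary and the one secondary amine of one spermidine, the amine being added last and cold so that N-acylation outruns aza-Michael addition to the ynamide; no stereo-element is formed.

**Step 2**
Reactants: 3 N1,N5,N10-tri(prop-2-ynoyl)spermidine; 4 bis(pinacolato)diboron
Product: 5 N1,N5,N10-tris[(E)-3-(4,4,5,5-tetramethyl-1,3,2-dioxaborolan-2-yl)prop-2-enoyl]spermidine (all three alkenes E)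
Conditions: 4 (3.15 equiv), CuCl (15 mol %), Xantphos (15 mol %), NaOtBu (18 mol %), MeOH (6 equiv), THF, Ar, 0 °C → rt; short silica pad
Reagents that add atoms: B2pin2, two further molecules (CC1(C)OB(OC1(C)C)B1OC(C)(C)C(C)(C)O1.CC1(C)OB(OC1(C)C)B1OC(C)(C)C(C)(C)O1)
Why: Cu(I)-catalysed conjugate protoboration of the three ynamides (boryl-cupration then protonolysis), one diboron per alkyne: L–Cu–Bpin adds syn with boron on the terminal β carbon and MeOH protonates Cα with retention, so B and C=O end up trans (E, also the thermodynamic isomer), and the normally electrophilic β carbon becomes a nucleophilic β-acylvinyl anion (sp2-homoenolate) equivalent.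

**Step 3**
Reactants: 5 N1,N5,N10-tris[(E)-3-(pinacolboryl)prop-2-enoyl]spermidine; 6 4-iodophenol
Product: 7 N(1),N(5),N(10)-(E)-tri-p-coumaroylspermidine
Conditions: 6 (3.6 equiv), Pd(dppf)Cl2·CH2Cl2 (9 mol %), K3PO4 (9 equiv), 1,4-dioxane/H2O 4:1, degassed, 70 °C; then aq. HCl to pH 5, EtOAc/n-BuOH extraction, chromatography
Reagents that add atoms: 4-iodophenol, two further molecules (Oc1ccc(I)cc1.Oc1ccc(I)cc1)
Why: Threefold Suzuki–Miyaura coupling in which each β-boryl acrylamide acts as a homoenolate-type (d3) donor towards one molecule of aryl iodide, so two carbons that are both acceptors in their parent forms (acrylamide Cβ and Ar–I) are joined; transmetalation and reductive elimination proceed with retention, so the E geometry from step 2 is carried into all three alkenes, and free ArOH and amide N–H are tolerated.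

**Compound list**
1 | spermidine | NCCCCNCCCN | starting material
2 | propiolic acid | C#CC(=O)O | starting material
3 | N1,N5,N10-tri(prop-2-ynoyl)spermidine | C#CC(=O)NCCCCN(CCCNC(=O)C#C)C(=O)C#C | intermediate
4 | bis(pinacolato)diboron | CC1(C)OB(OC1(C)C)B1OC(C)(C)C(C)(C)O1 | starting material
5 | N1,N5,N10-tris[(E)-3-(4,4,5,5-tetramethyl-1,3,2-dioxaborolan-2-yl)prop-2-enoyl]spermidine | O=C(/C=C/B1OC(C)(C)C(C)(C)O1)NCCCCN(CCCNC(=O)/C=C/B1OC(C)(C)C(C)(C)O1)C(=O)/C=C/B1OC(C)(C)C(C)(C)O1 | intermediate
6 | 4-iodophenol | Oc1ccc(I)cc1 | starting material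
7 | N(1),N(5),N(10)-(E)-tri-p-coumaroylspermidine | O=C(/C=C/c1ccc(O)cc1)NCCCCN(CCCNC(=O)/C=C/c1ccc(O)cc1)C(=O)/C=C/c1ccc(O)cc1 | target

**Totals**
Total steps: 3. Longest linear sequence: 3 (1 → 3 → 5 → 7).

**Steps most likely to fail, with fallbacks**

Step 3 (highest risk). Three couplings must all go to completion on one molecule, and the electron-poor alkenyl boronate can protodeboronate in hot aqueous base while the phenoxide of 6 slows oxidative addition. The fallback sets out from 5 and comes back at 7. Compound 5 is coupled with 4-iodophenyl acetate (3.6 equiv, Pd(dppf)Cl2, powdered K3PO4 with about 3 equiv H2O, dioxane, 70 °C), so the electrophile is electron-poor and no phenoxide is present during C–C bond formation. This gives N1,N5,N10-tris[(E)-4-acetoxycinnamoyl]spermidine F4; any partial loss of acetate is harmless. The crude material is then treated with K2CO3 in MeOH at rt and acidified to give 7.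

Step 2. Threefold borylation on a polar substrate can suffer from methoxide addition to the terminal ynamide, double borylation or incomplete conversion. The fallback sets out from 4, takes in 1, and comes back at 5, installing boron before the amides are made. Commercial tert-butyl propiolate is borylated with 4 under the same Cu/Xantphos/MeOH conditions to give tert-butyl (E)-3-(4,4,5,5-tetramethyl-1,3,2-dioxaborolan-2-yl)acrylate F2. TFA in CH2Cl2 then gives (E)-3-(4,4,5,5-tetramethyl-1,3,2-dioxaborolan-2-yl)acrylic acid F3. F3 (3.3 equiv) is coupled to 1 with a carbodiimide (EDC·HCl, HOBt, CH2Cl2, 0 °C) to give 5.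

Step 1. Amines can add in conjugate fashion to the activated propiolate or to the product, and N-acylurea formation lowers the yield of the tris-amide. The fallback sets out from 1 and comes back at 3. Compound 1 is acylated with commercial 3-(trimethylsilyl)propynoic acid (3.6 equiv, DCC, CH2Cl2, 0 °C), where the silyl group blocks the β carbon against aza-Michael attack. This gives N1,N5,N10-tris[3-(trimethylsilyl)prop-2-ynoyl]spermidine F1. Brief treatment with catalytic K2CO3 in MeOH at 0 °C removes the three silyl groups to give 3.

**Further compounds**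
F1 | step 1 | N1,N5,N10-tris[3-(trimethylsilyl)prop-2-ynoyl]spermidine | C[Si](C)(C)C#CC(=O)NCCCCN(CCCNC(=O)C#C[Si](C)(C)C)C(=O)C#C[Si](C)(C)C
F2 | step 2 | tert-butyl (E)-3-(4,4,5,5-tetramethyl-1,3,2-dioxaborolan-2-yl)acrylate | CC(C)(C)OC(=O)/C=C/B1OC(C)(C)C(C)(C)O1
F3 | step 2 | (E)-3-(4,4,5,5-tetramethyl-1,3,2-dioxaborolan-2-yl)acrylic acid | OC(=O)/C=C/B1OC(C)(C)C(C)(C)O1
F4 | step 3 | N1,N5,N10-tris[(E)-4-acetoxycinnamoyl]spermidine | CC(=O)Oc1ccc(/C=C/C(=O)NCCCCN(CCCNC(=O)/C=C/c2ccc(OC(C)=O)cc2)C(=O)/C=C/c2ccc(OC(C)=O)cc2)cc1
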